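If target in these flasks is made no faster than second substrate attacks it, the asked share suffers, and two times tell how far.

    starting material + free enzyme ⇌ first complex (K1 = 10.1 /M, k1 = 8.92 × 10⁵ /M/h)
    first complex ⇌ loaded enzyme + first product (K2 = 0.0236 M, k2 = 957 /h)
    second substrate + loaded enzyme ⇌ second complex (K3 = 210 /M, k3 = 1.02 × 10⁶ /M/h)
    second complex → free enzyme + target (k4 = 9170 /h)
    second substrate + target → over-reaction product (k5 = 6.08 /M/h)

the same everywhere: second substrate 0.0770 M; free enzyme 35 µM

| run | starting material | time | remark |
|---|---|---|---|
| theta | 0.070 M | 25 h | everything together in a closed stirred flask, run for 25 h |
| epsilon | 0.070 M |  | a single well-mixed tank run continuously and read at steady state, 75.0 h in it on average |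
| delta | 0.070 M |  | one stirred flow tank at steady state, fed with the mixture as stated, mean residence time 25 h |
| gamma | 0.070 M (fed, over 12.5 h) | 25 h | a stirred flask in which starting material is dosed at a steady rate over 12.5 h without added volume, worked up at 25 h |

- the stated concentrations are those of everything mixed, before any reaction; amounts are the same in each set-up
- the feed brings no volume worth counting
- run time (theta): 25 h

* the set-up with the highest share of target in all that became target or over-reaction product, at the outlet or at the end ("none" if the first two lie within 2 percentage points) (theta / epsilon / delta / gamma / none)
* share of target in all that became target or over-reaction product, at the outlet or at the end, theta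
* share of target in all that became target or over-reaction product, at the outlet or at the end, epsilon
* share of target in all that became target or over-reaction product, at the outlet or at the end, delta
* share of target in all that became target or over-reaction product, at the outlet or at the end, gamma

Everything is counted in fractions of the starting-material charge: x has passed the enzyme and o is over-reaction product, so target is x − o. Starting material is the smaller charge, but each x and each o takes one unit of second substrate, so b = 1.10 − x − o, and the excess is only 0.100.

At the start, before first product has built up, the split of first complex, at 957 /h, is slower than binding, its reversal and target release, so it is the rate-limiting step at that moment. At that starting pace, with first complex in equilibrium with free enzyme, the reckoned supply time for the whole charge is 5.05 h. The over-reaction runs as do/dt = b(x − o)/T, with attack time T = 2.35 h. Their ratio is 2.15, the race number: supply time over attack time.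

My reckoning takes do/dx = N·b·(x − o) and drops o on the right. That gives o near 0.465 at full conversion, more than the excess. So second substrate, the true limiting reagent, should vanish with starting material left, and the share is then (x − o)/x. Gamma doses over 12.5 h, longer than the enzyme time, so its race number becomes 5.32 and it should fall below theta. The reckoning gives no share and leaves the tanks open.

The forecast gave 62.2 % for theta, 68.8 % for epsilon, 65.6 % for delta and 54.2 % for gamma, with epsilon best; the excess, it says, “cannot cover it”.

The simulation gives 62.1 %, 68.8 %, 65.6 % and 54.2 %, in the same order, with epsilon best.

In theta at 2.50 h, target is made 1.99 times faster than it is used up, and its half-life by over-reaction, 2.8 h, is short against the 25 h run. Theta ends with second substrate at 0 %, starting material at 20.2 %, target at 49.5 % and over-reaction product at 30.2 %.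

A neighbour of theta, with 1.4 × 10⁻⁵ M of free enzyme and all else held, has a race number of 5.37. That is above the 4.18 where target and over-reaction product draw level. Computed, it ends with target at 32.3 %, over-reaction product at 38.8 % and a share of 45.4 %.

The numbers of this flask belong to no real substance; what happens was integrated by code.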